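**Plan**
- Each imidazole is cut at C2 (its two C–N bonds, with C4–C5 coming from glyoxal) back to an arylacetaldehyde, and so to two silyl-protected 2-hydroxyethyl arms.
- Ring B is numbered with C1 on the diaryl ether oxygen and C3 on the CH2 arm. After a hydroxyl is put back on C5, it is cut at C1–C2 and C5–C6 into an ethynyl ether of the ring A phenol (C1, C6) and a 3-substituted cyclobutenone (C2–C5).
- Enabling feature: ring B carries only the ether oxygen at C1 and the arm at C3, meta to each other. This is the pattern that an oxygen-substituted alkyne and a 3-substituted cyclobutenone assemble, so the C1–O bond comes in with the ring A phenol and is never made by coupling.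
- Forward order: ring A is bought and given its arm and the ethynyl ether; the four-membered ring is made from 3-butyn-1-ol and dichloroketene; ring B closes third; both imidazoles close last, in one operation.
- Stereochemistry: the target is achiral, so no stereocentre has to be set.

Key step: step 9

Remark: the two N–H tautomers of each imidazole are the same compound. The (E)-alkene of 8, the racemic centre of transient 19 and the alkene geometry of transient 20 all disappear on the way.

**Route**

Step 1
Reactants: 1 2-hydroxy-5-methoxybenzaldehyde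
Product: 2 2-ethenyl-4-methoxyphenol
Conditions: Ph3PCH3Br (2.5 equiv), KOtBu (2.5 equiv), THF, 0 °C to rt
Reagents that add atoms: methyltriphenylphosphonium bromide, C[P+](c1ccccc1)(c1ccccc1)c1ccccc1.[Br-]
Why: Wittig methylenation with an unstabilised ylide, the extra equivalent of base covering the phenol, is the standard entry to 2-vinylphenols from salicylaldehydes.

Step 2
Reactants: 2 2-ethenyl-4-methoxyphenol
Product: 4 2-(2-hydroxyethyl)-4-methoxyphenol, via bis-boryl adduct 3 (not isolated)
Conditions: 9-BBN (2.5 equiv), THF, 0 °C to rt; then 3 M NaOH, 30% H2O2, 0 °C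
Reagents that add atoms: hydrogen peroxide, OO
Why: Hydroboration–oxidation with the bulky 9-BBN should place boron on the terminal carbon of the styrene (one equivalent being consumed by the phenol O–H), and alkaline peroxide then converts C–B into C–OH and frees the phenol.

Step 3
Reactants: 4 2-(2-hydroxyethyl)-4-methoxyphenol
Product: 5 4-methoxy-2-[2-(triisopropylsilyloxy)ethyl]phenol
Conditions: TIPSCl (1.05 equiv), imidazole, CH2Cl2, 0 °C to rt
Reagents that add atoms: triisopropylsilyl chloride, CC(C)[Si](Cl)(C(C)C)C(C)C
Why: Imidazole-mediated silylation with the bulky chloride should take the unhindered primary alcohol ahead of the ortho-substituted phenol, and TIPS is chosen because it must later survive hot carbonate and n-BuLi.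

Step 4
Reactants: 5 4-methoxy-2-[2-(triisopropylsilyloxy)ethyl]phenol; 6 trichloroethylene
Product: 8 (E)-1,2-dichlorovinyl 4-methoxy-2-[2-(triisopropylsilyloxy)ethyl]phenyl ether, via dichloroacetylene 7 (not isolated)
Conditions: K2CO3, DMF, 70 °C
Reagents that add atoms: none
Why: Base-induced dehydrochlorination of trichloroethylene gives dichloroacetylene in situ, and anti addition of the phenoxide across it (nucleophilic addition to a haloalkyne) gives the (E)-dichlorovinyl ether.

Step 5
Reactants: 8 (E)-1,2-dichlorovinyl 4-methoxy-2-[2-(triisopropylsilyloxy)ethyl]phenyl ether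
Product: 11 ethynyl 4-methoxy-2-[2-(triisopropylsilyloxy)ethyl]phenyl ether, via chloroethynyl ether 9 (not isolated), via lithium acetylide 10 (not isolated)
Conditions: n-BuLi (2.3 equiv), THF, −78 to −40 °C; then H2O, −78 to 0 °C; kept cold and used at once
Reagents that add atoms: none
Why: Deprotonation and β-elimination of LiCl give the chloroalkynyl ether, chlorine–lithium exchange gives the lithium aryloxyacetylide, and protonation releases the terminal ynol ether (the dichlorovinyl ether route to ynol ethers).

Step 6
Reactants: 12 3-butyn-1-ol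
Product: 13 4-(triisopropylsilyloxy)but-1-yne
Conditions: TIPSCl, imidazole, CH2Cl2, 0 °C to rt
Reagents that add atoms: triisopropylsilyl chloride, CC(C)[Si](Cl)(C(C)C)C(C)C
Why: Routine silylation of a primary alcohol; the TIPS ether is chosen to withstand the ZnCl2 formed in the next step.

Step 7
Reactants: 13 4-(triisopropylsilyloxy)but-1-yne; 14 trichloroacetyl chloride
Product: 16 4,4-dichloro-3-[2-(triisopropylsilyloxy)ethyl]cyclobut-2-en-1-one, via dichloroketene 15 (not isolated)
Conditions: Zn–Cu couple, Et2O–DME, rt to gentle reflux, slow addition of 14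
Reagents that add atoms: none
Why: Dichloroketene, released by zinc dechlorination of the acid chloride, undergoes [2+2] cycloaddition with the terminal alkyne, whose CH carbon bonds to the ketene carbonyl carbon, so the side chain ends at C3; DME ties up the ZnCl2.

Step 8
Reactants: 16 4,4-dichloro-3-[2-(triisopropylsilyloxy)ethyl]cyclobut-2-en-1-one
Product: 17 3-[2-(triisopropylsilyloxy)ethyl]cyclobut-2-en-1-one
Conditions: Zn dust, AcOH, TMEDA, EtOH, 0 °C to rt
Reagents that add atoms: none
Why: Zinc reduction of the α,α-dichloroketone in buffered acetic acid (reductive dehalogenation through the zinc enolate) is the established way from dichlorocyclobutenones to cyclobutenones without opening the ring.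

Step 9
Reactants: 11 ethynyl 4-methoxy-2-[2-(triisopropylsilyloxy)ethyl]phenyl ether; 17 3-[2-(triisopropylsilyloxy)ethyl]cyclobut-2-en-1-one
Product: 22 3-{4-methoxy-2-[2-(triisopropylsilyloxy)ethyl]phenoxy}-5-[2-(triisopropylsilyloxy)ethyl]phenol, via vinylketene 18 (not isolated), via vinylcyclobutenone 19 (not isolated), via dienylketene 20 (not isolated), via cyclohexadienone 21 (not isolated)
Conditions: 11 (1.2 equiv), 17 (1.0 equiv), toluene, 80 °C then 110 °C, argon
Reagents that add atoms: none
Why: Heating opens cyclobutenone 17 by a four-electron electrocyclic reaction to vinylketene 18, which is captured by ynol ether 11 in a [2+2] cycloaddition (ring B bonds C1–C2 and C5–C6) to give vinylcyclobutenone 19; this opens again to dienylketene 20, whose six-electron electrocyclisation re-forms C4–C5 and gives cyclohexadienone 21, which enolises to phenol 22. The closest known reaction is the Danheiser benzannulation of cyclobutenones with alkoxy- and silyloxyalkynes, of which the aryloxyalkyne is a direct analogue. Ring B therefore closes in a pericyclic mode, by thermal disrotatory closure of the dienylketene to a six-membered carbocycle, after the transient four-membered ring has delivered the two intermolecular bonds. No stereocentre survives: the single centre of 19 forms as a racemate and is erased on ring opening, and because that opening is reversible the material is funnelled through the isomer of 20 in which the ketene and vinyl termini are cis. The one selectivity needed is the orientation of the [2+2] step, and the oxygen lone pair of 11 secures it by making the unsubstituted alkyne carbon the nucleophile that attacks the ketene carbonyl carbon, so the aryloxy group ends meta to both the new hydroxyl and the arm. An aryl ynol ether has no hydrogen on the carbon β to oxygen for retro-ene loss of ketene, so it should tolerate the temperature better than alkyl ynol ethers.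

Step 10
Reactants: 22 3-{4-methoxy-2-[2-(triisopropylsilyloxy)ethyl]phenoxy}-5-[2-(triisopropylsilyloxy)ethyl]phenol
Product: 23 3-{4-methoxy-2-[2-(triisopropylsilyloxy)ethyl]phenoxy}-5-[2-(triisopropylsilyloxy)ethyl]phenyl trifluoromethanesulfonate
Conditions: Tf2O, pyridine, CH2Cl2, 0 °C
Reagents that add atoms: trifluoromethanesulfonic anhydride, O=S(=O)(OS(=O)(=O)C(F)(F)F)C(F)(F)F
Why: O-Sulfonylation of the only free hydroxyl (aryl triflate formation) turns the surplus phenol oxygen into a leaving group under conditions that leave the silyl ethers untouched.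

Step 11
Reactants: 23 3-{4-methoxy-2-[2-(triisopropylsilyloxy)ethyl]phenoxy}-5-[2-(triisopropylsilyloxy)ethyl]phenyl trifluoromethanesulfonate
Product: 24 4-methoxy-2-[2-(triisopropylsilyloxy)ethyl]-1-{3-[2-(triisopropylsilyloxy)ethyl]phenoxy}benzene
Conditions: Pd(OAc)2 (5 mol %), 1,3-bis(diphenylphosphino)propane (5 mol %), Et3N, HCO2H, DMF, 70 °C
Reagents that add atoms: none
Why: Palladium-catalysed formate reduction of an aryl triflate (oxidative addition to zerovalent palladium, formate exchange, decarboxylation, C–H reductive elimination) removes the hydroxyl that the annulation leaves at C5, the chelating phosphine helping the electron-rich triflate.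

Step 12
Reactants: 24 4-methoxy-2-[2-(triisopropylsilyloxy)ethyl]-1-{3-[2-(triisopropylsilyloxy)ethyl]phenoxy}benzene
Product: 25 2-{3-[2-(2-hydroxyethyl)-4-methoxyphenoxy]phenyl}ethanol
Conditions: TBAF (2.5 equiv), THF, 0 °C to rt
Reagents that add atoms: none
Why: Fluoride-induced desilylation, driven by the strong Si–F bond, frees both primary alcohols at once.

Step 13
Reactants: 25 2-{3-[2-(2-hydroxyethyl)-4-methoxyphenoxy]phenyl}ethanol
Product: 26 2-{3-[4-methoxy-2-(2-oxoethyl)phenoxy]phenyl}acetaldehyde
Conditions: Dess–Martin periodinane (2.4 equiv), CH2Cl2, 0 °C to rt; crude product used at once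
Reagents that add atoms: none
Why: Dess–Martin oxidation works under neutral, non-enolising conditions and stops at the aldehyde, which suits the sensitive twofold arylacetaldehyde.

Step 14
Reactants: 26 2-{3-[4-methoxy-2-(2-oxoethyl)phenoxy]phenyl}acetaldehyde
Product: 27 Lepidine C, 2-({3-[2-(1H-imidazol-2-ylmethyl)-4-methoxyphenoxy]phenyl}methyl)-1H-imidazole
Conditions: glyoxal (40% aq.), conc. aq. NH3, MeOH, 0 °C to rt
Reagents that add atoms: glyoxal, O=CC=O; ammonia, N
Why: Debus–Radziszewski imidazole synthesis: each aldehyde condenses with two molecules of ammonia and one of glyoxal, the aldehyde carbon becoming C2 of an aromatic imidazole, so both heterocycles should close in one flask.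

**Compound list**
1 | 2-hydroxy-5-methoxybenzaldehyde | COc1ccc(O)c(C=O)c1 | starting material
2 | 2-ethenyl-4-methoxyphenol | COc1ccc(O)c(C=C)c1 | intermediate
3 | bis-boryl adduct, 9-{2-[2-(9-borabicyclo[3.3.1]nonan-9-yloxy)-5-methoxyphenyl]ethyl}-9-borabicyclo[3.3.1]nonane (formed in the flask) | COc1ccc(OB2C3CCCC2CCC3)c(CCB2C3CCCC2CCC3)c1 | intermediate
4 | 2-(2-hydroxyethyl)-4-methoxyphenol | COc1ccc(O)c(CCO)c1 | intermediate
5 | 4-methoxy-2-[2-(triisopropylsilyloxy)ethyl]phenol | COc1ccc(O)c(CCO[Si](C(C)C)(C(C)C)C(C)C)c1 | intermediate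
6 | trichloroethylene | ClC=C(Cl)Cl | starting material
7 | dichloroacetylene (formed in the flask) | ClC#CCl | intermediate
8 | (E)-1,2-dichlorovinyl 4-methoxy-2-[2-(triisopropylsilyloxy)ethyl]phenyl ether | COc1ccc(O/C(Cl)=C\Cl)c(CCO[Si](C(C)C)(C(C)C)C(C)C)c1 | intermediate
9 | chloroethynyl 4-methoxy-2-[2-(triisopropylsilyloxy)ethyl]phenyl ether (formed in the flask) | COc1ccc(OC#CCl)c(CCO[Si](C(C)C)(C(C)C)C(C)C)c1 | intermediate
10 | lithium acetylide of 11 (formed in the flask) | COc1ccc(OC#C[Li])c(CCO[Si](C(C)C)(C(C)C)C(C)C)c1 | intermediate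
11 | ethynyl 4-methoxy-2-[2-(triisopropylsilyloxy)ethyl]phenyl ether | COc1ccc(OC#C)c(CCO[Si](C(C)C)(C(C)C)C(C)C)c1 | intermediate
12 | 3-butyn-1-ol | C#CCCO | starting material
13 | 4-(triisopropylsilyloxy)but-1-yne | C#CCCO[Si](C(C)C)(C(C)C)C(C)C | intermediate
14 | trichloroacetyl chloride | O=C(Cl)C(Cl)(Cl)Cl | starting material
15 | dichloroketene (formed in the flask) | O=C=C(Cl)Cl | intermediate
16 | 4,4-dichloro-3-[2-(triisopropylsilyloxy)ethyl]cyclobut-2-en-1-one | O=C1C=C(CCO[Si](C(C)C)(C(C)C)C(C)C)C1(Cl)Cl | intermediate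
17 | 3-[2-(triisopropylsilyloxy)ethyl]cyclobut-2-en-1-one | O=C1C=C(CCO[Si](C(C)C)(C(C)C)C(C)C)C1 | intermediate
18 | vinylketene, 3-methylidene-5-(triisopropylsilyloxy)pent-1-en-1-one (formed in the flask) | C=C(CCO[Si](C(C)C)(C(C)C)C(C)C)C=C=O | intermediate
19 | vinylcyclobutenone, 3-{4-methoxy-2-[2-(triisopropylsilyloxy)ethyl]phenoxy}-4-[4-(triisopropylsilyloxy)but-1-en-2-yl]cyclobut-2-en-1-one, racemic (formed in the flask) | COc1ccc(OC2=CC(=O)C2C(=C)CCO[Si](C(C)C)(C(C)C)C(C)C)c(CCO[Si](C(C)C)(C(C)C)C(C)C)c1 | intermediate
20 | dienylketene, (3E)-3-{4-methoxy-2-[2-(triisopropylsilyloxy)ethyl]phenoxy}-5-[2-(triisopropylsilyloxy)ethyl]hexa-1,3,5-trien-1-one, ketene and vinyl termini cis (formed in the flask) | COc1ccc(O/C(C=C=O)=C/C(=C)CCO[Si](C(C)C)(C(C)C)C(C)C)c(CCO[Si](C(C)C)(C(C)C)C(C)C)c1 | intermediate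
21 | cyclohexadienone, 3-{4-methoxy-2-[2-(triisopropylsilyloxy)ethyl]phenoxy}-5-[2-(triisopropylsilyloxy)ethyl]cyclohexa-2,4-dien-1-one (formed in the flask) | COc1ccc(OC2=CC(=O)CC(CCO[Si](C(C)C)(C(C)C)C(C)C)=C2)c(CCO[Si](C(C)C)(C(C)C)C(C)C)c1 | intermediate
22 | 3-{4-methoxy-2-[2-(triisopropylsilyloxy)ethyl]phenoxy}-5-[2-(triisopropylsilyloxy)ethyl]phenol | COc1ccc(Oc2cc(O)cc(CCO[Si](C(C)C)(C(C)C)C(C)C)c2)c(CCO[Si](C(C)C)(C(C)C)C(C)C)c1 | intermediate
23 | 3-{4-methoxy-2-[2-(triisopropylsilyloxy)ethyl]phenoxy}-5-[2-(triisopropylsilyloxy)ethyl]phenyl trifluoromethanesulfonate | COc1ccc(Oc2cc(OS(=O)(=O)C(F)(F)F)cc(CCO[Si](C(C)C)(C(C)C)C(C)C)c2)c(CCO[Si](C(C)C)(C(C)C)C(C)C)c1 | intermediate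
24 | 4-methoxy-2-[2-(triisopropylsilyloxy)ethyl]-1-{3-[2-(triisopropylsilyloxy)ethyl]phenoxy}benzene | COc1ccc(Oc2cccc(CCO[Si](C(C)C)(C(C)C)C(C)C)c2)c(CCO[Si](C(C)C)(C(C)C)C(C)C)c1 | intermediate
25 | 2-{3-[2-(2-hydroxyethyl)-4-methoxyphenoxy]phenyl}ethanol | COc1ccc(Oc2cccc(CCO)c2)c(CCO)c1 | intermediate
26 | 2-{3-[4-methoxy-2-(2-oxoethyl)phenoxy]phenyl}acetaldehyde | COc1ccc(Oc2cccc(CC=O)c2)c(CC=O)c1 | intermediate
27 | Lepidine C | COc1ccc(Oc2cccc(Cc3ncc[nH]3)c2)c(Cc2ncc[nH]2)c1 | target

**Step count**
Total: 14 steps. Longest linear sequence: 11 steps (steps 1–5, then 9–14); steps 6–8 form the second branch.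

**Steps most likely to fail**

Step 9. Thermal oligomerisation of the terminal ynol ether may outrun its capture by the vinylketene, and the product phenol may be O-acylated by the vinylketene. Fallback: the diaryl ether would be made by Ullmann coupling of a preformed ring B. It sets out from phenol 5. Commercial 2-(3-bromophenyl)ethanol would be silylated (TIPSCl, imidazole, CH2Cl2) to [2-(3-bromophenyl)ethoxy]triisopropylsilane F1, and 5 and F1 would be coupled with CuI, picolinic acid and K3PO4 in DMSO at 90 °C. This comes back to the route at 24 and makes steps 4 to 11 unnecessary.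

Step 5. The terminal aryl ethynyl ether may be lost through hydration or polymerisation during work-up and concentration. Fallback: it sets out from 8. The lithium acetylide 10 would be quenched with TMSCl in place of water to give the storable, chromatographable {4-methoxy-2-[2-(triisopropylsilyloxy)ethyl]phenoxy}ethynyl(trimethyl)silane F2. Heating F2 with cyclobutenone 17 in toluene at 110 °C should give 3-{4-methoxy-2-[2-(triisopropylsilyloxy)ethyl]phenoxy}-5-[2-(triisopropylsilyloxy)ethyl]-2-(trimethylsilyl)phenol F3, with silicon on the carbon between the two oxygens. Ipso-protodesilylation of this very electron-rich arylsilane with trifluoroacetic acid in CH2Cl2 at 0 °C would come back to the route at 22.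

Step 14. The twofold arylacetaldehyde may undergo aldol self-condensation and enamine formation in ammonia, so that one or both imidazole closures stall. Fallback: it sets out from diol 25 and avoids the dialdehyde. Oxidation with catalytic TEMPO, PhI(OAc)2 and NH4OAc in MeCN–H2O would give 2-{3-[2-(cyanomethyl)-4-methoxyphenoxy]phenyl}acetonitrile F4. A Pinner reaction (HCl gas, MeOH, 0 °C) would give the bis(methyl imidate) dihydrochloride F5, and aminoacetaldehyde dimethyl acetal in MeOH would convert it into the bis[N-(2,2-dimethoxyethyl)amidine] dihydrochloride F6. Warming F6 in 2 M aqueous HCl and then basifying would close both imidazoles and come back to the route at 27.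

**Further compounds**
F1 | step 9 | [2-(3-bromophenyl)ethoxy]triisopropylsilane | Brc1cccc(CCO[Si](C(C)C)(C(C)C)C(C)C)c1
F2 | step 5 | {4-methoxy-2-[2-(triisopropylsilyloxy)ethyl]phenoxy}ethynyl(trimethyl)silane | COc1ccc(OC#C[Si](C)(C)C)c(CCO[Si](C(C)C)(C(C)C)C(C)C)c1
F3 | step 5 | 3-{4-methoxy-2-[2-(triisopropylsilyloxy)ethyl]phenoxy}-5-[2-(triisopropylsilyloxy)ethyl]-2-(trimethylsilyl)phenol | COc1ccc(Oc2cc(CCO[Si](C(C)C)(C(C)C)C(C)C)cc(O)c2[Si](C)(C)C)c(CCO[Si](C(C)C)(C(C)C)C(C)C)c1
F4 | step 14 | 2-{3-[2-(cyanomethyl)-4-methoxyphenoxy]phenyl}acetonitrile | COc1ccc(Oc2cccc(CC#N)c2)c(CC#N)c1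
F5 | step 14 | methyl 2-{3-[4-methoxy-2-(2-imino-2-methoxyethyl)phenoxy]phenyl}acetimidate dihydrochloride | COc1ccc(Oc2cccc(CC(=N)OC)c2)c(CC(=N)OC)c1.Cl.Cl
F6 | step 14 | N-(2,2-dimethoxyethyl)-2-{3-[2-{2-[(2,2-dimethoxyethyl)amino]-2-iminoethyl}-4-methoxyphenoxy]phenyl}acetamidine dihydrochloride | COc1ccc(Oc2cccc(CC(=N)NCC(OC)OC)c2)c(CC(=N)NCC(OC)OC)c1.Cl.Cl
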